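**Plan**

1. Retrosynthetic cuts, in order: the C7 angelate; the nine-membered lactone at its C=C (metathesis) and at the tertiary ester O–C8; the acetyl–C8 bond; then, together, C6–C7 and C4–C3a of the tetrahydropyran; last, the lactone aldehyde back to an auxiliary aldol of a succinate imide with acrolein. Locants follow the hexahydrofuro[3,4-c]pyran core: C1 lactone carbinol, C3 lactone C=O, C3a, C4 (OCH2), O5, C6, C7 (carbinol), C7a; C8 is the quaternary carbon on C6.
2. Feature used: in the O5 ring, C6 lies between carbinol C7 and C8, which can be a ketone carbon (aldol retron). C4 is an O-bound methylene β to the lactone carbonyl C3, so it is an oxocarbenium carbon within reach of the lactone α-carbon C3a. The ring is therefore the union of a 4-formylbutanolide (C3a donor, C7 acceptor) with MOM-protected hydroxyacetone (C6 donor, C4 acceptor).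
3. Forward order: γ-lactone (steps 1 to 5), tetrahydropyran by union of the two fragments (step 7), C8 and its ester (steps 9 and 10), nine-membered lactone (step 11), angelate last (step 13).
4. Stereochemistry: C1 and C7a come from the oxazolidinone-controlled syn-aldol; C7, C6 and C3a are relayed from C7a in step 7; C8 is set by chelation-controlled addition next to C6. The ring alkene is Z by ring size and the side-chain alkene comes from angelic acid.

Key step: step 7

Remark: descriptors are given per compound by the sequence rules, so the label at C7a alternates between R and S with the group on O7 although no centre is inverted; the four starting materials are taken as commercial.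

**Step 1**
Reactants: 1 (S)-4-benzyl-1,3-oxazolidin-2-one; 2 methyl 4-chloro-4-oxobutanoate
Product: 3 methyl 4-[(4S)-4-benzyl-2-oxo-1,3-oxazolidin-3-yl]-4-oxobutanoate
Conditions: n-BuLi, THF, −78 °C; then 2, −78 → 0 °C
Reagents that add atoms: none
Why: N-acylation of the lithiated oxazolidinone by the acid chloride (imide formation) is fast at −78 °C and chemoselective over the methyl ester, and no stereocentre is formed.

**Step 2**
Reactants: 3 succinate imide; 4 acrolein
Product: 5 methyl (3S,4R)-3-[(4S)-4-benzyl-2-oxo-1,3-oxazolidine-3-carbonyl]-4-hydroxyhex-5-enoate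
Conditions: Bu2BOTf, iPr2NEt, CH2Cl2, −78 → 0 °C; 4, −78 → 0 °C; pH 7 buffer, MeOH, H2O2, 0 °C
Reagents that add atoms: none
Why: Evans syn-aldol reaction, in which the (Z)-boron enolate of 3 should add to acrolein through a Zimmerman–Traxler chair on the face away from the benzyl group and so set C3 (S) and C4 (R) of 5, the future C7a and C1.

**Step 3**
Reactants: 5 syn-aldol
Product: 6 (4S)-4-benzyl-3-[(2R,3S)-5-oxo-2-vinyltetrahydrofuran-3-carbonyl]-1,3-oxazolidin-2-one
Conditions: TsOH·H2O (cat.), toluene, 50 °C
Reagents that add atoms: none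
Why: Acid-catalysed transesterification of the C4 hydroxyl onto the γ-ester (5-exo-trig lactonisation) should close the butanolide with both stereocentres untouched, the syn-aldol giving the trans-2,3-disubstituted lactone.

**Step 4**
Reactants: 6 lactone imide
Product: 7 (2R,3S)-5-oxo-2-vinyltetrahydrofuran-3-carboxylic acid
Conditions: LiOH, H2O2, THF/H2O, 0 °C; Na2SO3; HCl to pH 2
Reagents that add atoms: hydrogen peroxide, OO
Why: Hydroperoxide cleavage of the N-acyl oxazolidinone (attack of LiOOH at the exocyclic carbonyl) should free the acid and return the auxiliary, any lactone opened by hydroxide closing again on acidification, and the α-centre is not expected to epimerise at 0 °C.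

**Step 5**
Reactants: 7 lactone acid
Product: 9 (2R,3S)-5-oxo-2-vinyltetrahydrofuran-3-carbaldehyde, via acid chloride 8 (not isolated)
Conditions: (COCl)2, DMF (cat.), CH2Cl2, 0 → 23 °C; concentrate; Bu3SnH, Pd(PPh3)4 (cat.), THF, 23 °C
Reagents that add atoms: none
Why: Acid chloride formation and palladium-catalysed hydride transfer from Bu3SnH (reduction of an acid chloride to an aldehyde) should stop at the aldehyde, leave lactone and vinyl group untouched, and avoid a hydroxymethyl lactone that could translactonise.

**Step 6**
Reactants: 10 hydroxyacetone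
Product: 11 1-(methoxymethoxy)propan-2-one
Conditions: MOMCl, iPr2NEt, CH2Cl2, 0 → 23 °C
Reagents that add atoms: chloromethyl methyl ether, COCCl
Why: O-alkylation of the primary hydroxyl by chloromethyl methyl ether under amine base (MOM ether formation) is routine and installs the future C4 as a formaldehyde acetal carbon.

**Step 7**
Reactants: 9 lactone aldehyde; 11 MOM-protected hydroxyacetone
Product: 13 (1R,3aS,6S,7S,7aR)-6-acetyl-7-hydroxy-1-vinylhexahydro-1H-furo[3,4-c]pyran-3-one, via titanium aldolate 12 (not isolated)
Conditions: 11, TiCl4 (1.2 equiv), iPr2NEt (1.3 equiv), CH2Cl2, −78 °C; 9, −78 °C; then TiCl4 (2 equiv), iPr2NEt (2 equiv), −78 → 0 °C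
Reagents that add atoms: none
Why: Proposed new method: the chelated (Z)-titanium enolate of 11 should add to aldehyde 9 through a closed chair transition state to give aldolate 12 (C6–C7), and the second charge of TiCl4 then ionises the MOM acetal to the O5=C4 oxocarbenium ion while TiCl4 and amine soft-enolise the lactone, whose α-carbon C3a closes the tetrahydropyran by a 6-(enolexo)-endo-trig attack (C4–C3a). The closest known reaction types are the titanium aldol of α-alkoxy ketones, the alkoxymethylation of titanium enolates by formaldehyde acetals or chloromethyl ethers, Prins-type closures of MOM ethers, and aldol–Prins cascades in which an aldol step leaves a tethered oxocarbenium ion; their union in one flask on a lactone enolate is the untested part. C7 should be set by 1,2-induction from C7a (the anti-Felkin sense usual for (Z)-enolates), and because the product is a cyclic aldol an axial C7 oxygen, syn-diaxial to the C3a–C3 bond, could still revert by retro-aldol and re-close to the equatorial alcohol. C6 is under thermodynamic control, since the α-alkoxy ketone epimerises through its titanium enolate to the equatorial acetyl group trans to O7, and C3a is fixed by the tether, because the electrophile is delivered from the C7a side chain and only the cis-fused bicycle can form. The step needs closure at C3a: closure through the O7 oxygen (which would lead to a tetrahydrofuran) or through the methyl ketone enolate would be 5-endo, and methylene acetal formation between O7 and O5 is reversible under TiCl4, so the 6-endo C–C bond should be the only irreversible exit. Running the aldol at −78 °C before the second charge protects the β-acyloxy aldehyde from elimination and the MOM group from early cleavage.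

**Step 8**
Reactants: 13 hydroxy ketone
Product: 14 (1R,3aS,6S,7S,7aS)-6-acetyl-7-[(tert-butyldimethylsilyl)oxy]-1-vinylhexahydro-1H-furo[3,4-c]pyran-3-one
Conditions: TBSOTf, 2,6-lutidine, CH2Cl2, −78 °C
Reagents that add atoms: tert-butyldimethylsilyl triflate, CC(C)(C)[Si](C)(C)OS(=O)(=O)C(F)(F)F
Why: Silyl ether formation with a silyl triflate and a hindered pyridine base should protect the equatorial C7 hydroxyl without enolising the ketone at −78 °C, and it blocks retro-aldol and chelation by O7 in the next step.

**Step 9**
Reactants: 14 silyl ether ketone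
Product: 16 (2R)-3-ethoxy-2-[(1R,3aS,6S,7S,7aS)-7-[(tert-butyldimethylsilyl)oxy]-3-oxo-1-vinylhexahydro-1H-furo[3,4-c]pyran-6-yl]but-3-en-2-yl 2-methylprop-2-enoate, via bromomagnesium alkoxide 15 (not isolated)
Conditions: CH2=CHOEt, t-BuLi, THF, −78 → 0 °C; MgBr2·OEt2, −78 °C; 14, −78 °C; then methacrylic anhydride, DMAP (cat.), −78 → 23 °C
Reagents that add atoms: ethyl vinyl ether (used as 1-ethoxyvinyllithium), C=COCC; methacrylic anhydride, CC(=C)C(=O)OC(=O)C(C)=C
Why: Chelation-controlled 1,2-addition of an acyl anion equivalent, in which magnesium bridges the ketone oxygen and ring oxygen O5 so that the 1-ethoxyvinyl group enters from the side of the C6 hydrogen and sets C8 (R), the activated ketone reacting faster than the lactone at −78 °C, followed by O-acylation of the tertiary alkoxide 15 in the same flask.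

**Step 10**
Reactants: 16 enol ether methacrylate
Product: 17 (2R)-3-oxo-2-[(1R,3aS,6S,7S,7aS)-7-[(tert-butyldimethylsilyl)oxy]-3-oxo-1-vinylhexahydro-1H-furo[3,4-c]pyran-6-yl]butan-2-yl 2-methylprop-2-enoate
Conditions: 0.5 M aq. HCl, THF, 0 °C
Reagents that add atoms: water, O
Why: Acid-catalysed hydrolysis of the enol ether (C-protonation, hemiketal, loss of ethanol) should unveil the methyl ketone under conditions too mild to cleave the TBS ether or the esters, and C8 is quaternary and cannot epimerise.

**Step 11**
Reactants: 17 diene ketone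
Product: 18 TBS-protected tricycle (1R,3aS,6S,7S,7aS,8R): the core of 14 in which C8 (methyl, acetyl) is joined through its oxygen to the carbonyl of a (Z)-2-methylprop-2-enoate whose β-carbon is bonded to C1 (nine-membered lactone), C7 OTBS
Conditions: second-generation Hoveyda–Grubbs catalyst (cat.), toluene, high dilution, 100 °C
Reagents that add atoms: none
Why: Ring-closing metathesis, in which the catalyst should load on the monosubstituted C1 vinyl group and close onto the methacrylate, the nine-membered ring allowing only the Z enoate, while the cis-fused bicycle holds the two alkenes close and high dilution disfavours dimerisation.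

**Step 12**
Reactants: 18 TBS-protected tricycle
Product: 19 tricyclic alcohol (1R,3aS,6S,7S,7aR,8R): 18 with a free C7 hydroxyl
Conditions: HF·pyridine, pyridine, THF, 0 → 23 °C
Reagents that add atoms: none
Why: Desilylation with buffered HF·pyridine (Si–O cleavage by fluoride) avoids basic conditions, so the α-acyloxy ketone, both lactones and the C8 ester should survive and no stereocentre is touched.

**Step 13**
Reactants: 19 tricyclic alcohol
Product: 20 CNP0342803.2, the C7 angelate (1R,3aS,6S,7S,7aS,8R)
Conditions: angelic acid, 2,4,6-trichlorobenzoyl chloride, Et3N, toluene, 23 °C; then 19, 80 °C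
Reagents that add atoms: angelic acid, C/C=C(/C)C(=O)O
Why: Yamaguchi-type esterification through the mixed anhydride of angelic acid, run without a nucleophilic catalyst, should acylate the C7 hydroxyl with retention at C7 and without Z to E isomerisation of the angelate to the tiglate.

**Compound list**

1 | (S)-4-benzyl-1,3-oxazolidin-2-one | O=C1OC[C@H](Cc2ccccc2)N1 | starting material
2 | methyl 4-chloro-4-oxobutanoate | COC(=O)CCC(Cl)=O | starting material
3 | methyl 4-[(4S)-4-benzyl-2-oxo-1,3-oxazolidin-3-yl]-4-oxobutanoate | COC(=O)CCC(=O)N1[C@@H](Cc2ccccc2)COC1=O | intermediate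
4 | acrolein | C=CC=O | starting material
5 | methyl (3S,4R)-3-[(4S)-4-benzyl-2-oxo-1,3-oxazolidine-3-carbonyl]-4-hydroxyhex-5-enoate | COC(=O)C[C@H](C(=O)N1[C@@H](Cc2ccccc2)COC1=O)[C@H](O)C=C | intermediate
6 | (4S)-4-benzyl-3-[(2R,3S)-5-oxo-2-vinyltetrahydrofuran-3-carbonyl]-1,3-oxazolidin-2-one | O=C([C@H]1CC(=O)O[C@@H]1C=C)N1[C@@H](Cc2ccccc2)COC1=O | intermediate
7 | (2R,3S)-5-oxo-2-vinyltetrahydrofuran-3-carboxylic acid | OC(=O)[C@H]1CC(=O)O[C@@H]1C=C | intermediate
8 | (2R,3S)-5-oxo-2-vinyltetrahydrofuran-3-carbonyl chloride | ClC(=O)[C@H]1CC(=O)O[C@@H]1C=C | intermediate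
9 | (2R,3S)-5-oxo-2-vinyltetrahydrofuran-3-carbaldehyde | O=C[C@H]1CC(=O)O[C@@H]1C=C | intermediate
10 | hydroxyacetone (1-hydroxypropan-2-one) | CC(=O)CO | starting material
11 | 1-(methoxymethoxy)propan-2-one | CC(=O)COCOC | intermediate
12 | (3R,4S)-4-hydroxy-3-(methoxymethoxy)-4-[(2R,3R)-5-oxo-2-vinyltetrahydrofuran-3-yl]butan-2-one, present as its trichlorotitanium aldolate (free aldol shown) | CC(=O)[C@H](OCOC)[C@@H](O)[C@H]1CC(=O)O[C@@H]1C=C | intermediate
13 | (1R,3aS,6S,7S,7aR)-6-acetyl-7-hydroxy-1-vinylhexahydro-1H-furo[3,4-c]pyran-3-one | CC(=O)[C@H]1OC[C@H]2C(=O)O[C@H](C=C)[C@H]2[C@@H]1O | intermediate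
14 | (1R,3aS,6S,7S,7aS)-6-acetyl-7-[(tert-butyldimethylsilyl)oxy]-1-vinylhexahydro-1H-furo[3,4-c]pyran-3-one | CC(=O)[C@H]1OC[C@H]2C(=O)O[C@H](C=C)[C@H]2[C@@H]1O[Si](C)(C)C(C)(C)C | intermediate
15 | bromomagnesium (2R)-3-ethoxy-2-[(1R,3aS,6S,7S,7aS)-7-[(tert-butyldimethylsilyl)oxy]-3-oxo-1-vinylhexahydro-1H-furo[3,4-c]pyran-6-yl]but-3-en-2-olate | Br[Mg]O[C@@](C)(C(=C)OCC)[C@H]1OC[C@H]2C(=O)O[C@H](C=C)[C@H]2[C@@H]1O[Si](C)(C)C(C)(C)C | intermediate
16 | (2R)-3-ethoxy-2-[(1R,3aS,6S,7S,7aS)-7-[(tert-butyldimethylsilyl)oxy]-3-oxo-1-vinylhexahydro-1H-furo[3,4-c]pyran-6-yl]but-3-en-2-yl 2-methylprop-2-enoate | C=C(C)C(=O)O[C@@](C)(C(=C)OCC)[C@H]1OC[C@H]2C(=O)O[C@H](C=C)[C@H]2[C@@H]1O[Si](C)(C)C(C)(C)C | intermediate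
17 | (2R)-3-oxo-2-[(1R,3aS,6S,7S,7aS)-7-[(tert-butyldimethylsilyl)oxy]-3-oxo-1-vinylhexahydro-1H-furo[3,4-c]pyran-6-yl]butan-2-yl 2-methylprop-2-enoate | C=C(C)C(=O)O[C@@](C)(C(C)=O)[C@H]1OC[C@H]2C(=O)O[C@H](C=C)[C@H]2[C@@H]1O[Si](C)(C)C(C)(C)C | intermediate
18 | TBS-protected tricycle (1R,3aS,6S,7S,7aS,8R), nine-membered (Z)-enoate lactone closed, C7 OTBS | CC(C)(C)[Si](C)(C)O[C@H]1[C@@H]2[C@H]3/C=C(/C)C(=O)O[C@@](C)(C(C)=O)[C@H]1OC[C@H]2C(=O)O3 | intermediate
19 | tricyclic alcohol (1R,3aS,6S,7S,7aR,8R), C7 OH | O[C@H]1[C@@H]2[C@H]3/C=C(/C)C(=O)O[C@@](C)(C(C)=O)[C@H]1OC[C@H]2C(=O)O3 | intermediate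
20 | CNP0342803.2, C7 angelate (1R,3aS,6S,7S,7aS,8R) | C/C=C(/C)C(=O)O[C@H]1[C@@H]2[C@H]3/C=C(/C)C(=O)O[C@@](C)(C(C)=O)[C@H]1OC[C@H]2C(=O)O3 | target

**Step count and risks**

Total steps: 13. Longest linear sequence: 12 steps (steps 1 to 5 and 7 to 13; step 6 is a one-step branch).

Steps most likely to fail:

1. Step 7 (Proposed new method). The lactone may be enolised too slowly by TiCl4 and amine, so that the aldolate is diverted into a methylene acetal between O7 and O5 or loses water; facial selectivity at C7 may be low, and the β-acyloxy aldehyde may eliminate before the aldol. The fallback uses known chemistry and sets out from 9 and 11. The titanium aldol alone is run at −78 °C and quenched, and aldol 12 is isolated. TBSOTf and 2,6-lutidine give the silyl ether F1 (C7 OTBS, MOM ether intact). TMSOTf and Et3N in CH2Cl2 at 0 °C then silylate the lactone to its silyl ketene acetal and ionise the MOM acetal, and a Mukaiyama-type addition of the ketene acetal to the oxocarbenium ion closes the ring. Aqueous acid work-up and DBU equilibration of C6 should give 14, where the fallback rejoins the route; step 8 is then not needed.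

2. Step 11. Closure onto the electron-poor 1,1-disubstituted alkene may be slow, with dimerisation through the vinyl group and catalyst decomposition at the temperature needed. The fallback sets out from 14. The addition of step 9 is repeated, but the alkoxide is trapped with 2-(diethoxyphosphoryl)propanoyl chloride to give phosphonate ester F2. Mild aqueous HCl unveils the ketone in acetyl phosphonate F3. Ozonolysis of the only alkene (O3, CH2Cl2, −78 °C; PPh3) gives aldehyde F4. An intramolecular Horner–Wadsworth–Emmons reaction (LiCl, iPr2NEt, MeCN, high dilution) should close the nine-membered Z enoate and rejoin the route at 18.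

3. Step 9. The organometallic may attack the lactone, chelation control at C8 may erode, and acylation of the crowded tertiary alkoxide may be incomplete. The fallback sets out from 14. Ethynylmagnesium bromide, a smaller and less basic acyl anion equivalent, is added under the same chelation control, and the less hindered propargylic alkoxide is trapped with methacrylic anhydride to give propargylic methacrylate F5. Gold-catalysed hydration of the terminal alkyne (Ph3PAuNTf2, wet dioxane), directed to the internal carbon by the neighbouring ester, should give methyl ketone 17, where the fallback rejoins the route.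

**Further compounds**

F1 | step 7 | (3R,4S)-4-[(tert-butyldimethylsilyl)oxy]-3-(methoxymethoxy)-4-[(2R,3S)-5-oxo-2-vinyltetrahydrofuran-3-yl]butan-2-one | CC(=O)[C@H](OCOC)[C@@H](O[Si](C)(C)C(C)(C)C)[C@H]1CC(=O)O[C@@H]1C=C
F2 | step 11 | C8 2-(diethoxyphosphoryl)propanoate of the 1-ethoxyvinyl carbinol derived from 14 | CCOP(=O)(OCC)C(C)C(=O)O[C@@](C)(C(=C)OCC)[C@H]1OC[C@H]2C(=O)O[C@H](C=C)[C@H]2[C@@H]1O[Si](C)(C)C(C)(C)C
F3 | step 11 | C8 2-(diethoxyphosphoryl)propanoate with the acetyl group unveiled | CCOP(=O)(OCC)C(C)C(=O)O[C@@](C)(C(C)=O)[C@H]1OC[C@H]2C(=O)O[C@H](C=C)[C@H]2[C@@H]1O[Si](C)(C)C(C)(C)C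
F4 | step 11 | C1 aldehyde of F3 (vinyl cleaved to formyl) | CCOP(=O)(OCC)C(C)C(=O)O[C@@](C)(C(C)=O)[C@H]1OC[C@H]2C(=O)O[C@H](C=O)[C@H]2[C@@H]1O[Si](C)(C)C(C)(C)C
F5 | step 9 | propargylic methacrylate: C8 bearing methyl, ethynyl and 2-methylprop-2-enoyloxy on the core of 14 | C=C(C)C(=O)O[C@@](C)(C#C)[C@H]1OC[C@H]2C(=O)O[C@H](C=C)[C@H]2[C@@H]1O[Si](C)(C)C(C)(C)C
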